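**Retrosynthetic overview**

- Target 30 comes from its hepta-O-benzyl ether 29 by hydrogenolysis, and 29 from the bicyclic vinylogous ester 25, whose carbocycle is dehydrogenated last to ring A of the upper flavan, erasing C4a.
- 25 comes from the trans-4,6-diaryl δ-lactone 16 and the α-silylated methyl vinyl ketone 21: Michael addition (C4a–C5), Claisen closure (C8–C8a), reclosure of O1 on C8a.
- 16 comes from the diaryl cuprate of 8-lithio-hexa-O-benzylgallocatechin and the (S)-6-aryl-5,6-dihydropyran-2-one 7 (interflavan C4–C8 bond, anti to the C6 aryl).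
- 7 comes from 4-benzyloxybenzaldehyde (Brown allylboration, acryloylation, ring-closing metathesis); bromide 12 comes from (+)-gallocatechin (benzylation, bromination).
- Feature: ring A of the upper flavan carries only the C7 hydroxyl, and without it ring C is a δ-lactone (C8a carbonyl, C4a α-carbon, O1 ring oxygen) on which the 2,4-trans aryl pair can be set by conjugate addition. Ring order: gallocatechin rings kept intact, then ring C as lactone, then ring A, aromatised last.

Key step: step 10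

Remarks on the chemistry:
- The gallocatechin unit is carried with all six hydroxyls benzylated (five phenols and the C3 alcohol), so 16 is a hexa-O-benzylgallocatechin-8-yl lactone.
- (−)-Ipc2B(allyl) is assumed to be used as its commercial pentane solution. The assignment that this (+)-α-pinene-derived reagent gives the (S)-alcohol with aryl aldehydes should be confirmed on 4 before going on.
- In 25 the C5 methylene at C4a is trans to the C4 aryl (H-4a is cis to it).

**Step 1**
Reactants: 1 4-benzyloxybenzaldehyde; 2 (−)-B-allyldiisopinocampheylborane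
Product: 4 (S)-1-[4-(benzyloxy)phenyl]but-3-en-1-ol, via diisopinocampheylborinic ester 3 (not isolated)
Conditions: 2 (1 M in pentane), Et2O, −78 °C; then 3 M NaOH, 30% H2O2, 0 °C → rt
Reagents that add atoms: (−)-B-allyldiisopinocampheylborane (2), C=CCB([C@@H]1C[C@@H]2C[C@H]([C@H]1C)C2(C)C)[C@@H]1C[C@@H]2C[C@H]([C@H]1C)C2(C)C
Why: Brown allylboration through a chair Zimmerman–Traxler transition state, in which the isopinocampheyl groups of the (+)-α-pinene-derived reagent should direct allyl to the Si face of the aryl aldehyde and so give the (S)-carbinol that becomes C2 of the upper flavan.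

**Step 2**
Reactants: 4 (S)-1-[4-(benzyloxy)phenyl]but-3-en-1-ol; 5 acryloyl chloride
Product: 6 (S)-1-[4-(benzyloxy)phenyl]but-3-en-1-yl acrylate
Conditions: Et3N, DMAP (cat.), CH2Cl2, 0 °C
Reagents that add atoms: acryloyl chloride (5), C=CC(Cl)=O
Why: Base-mediated O-acylation of a secondary alcohol with an acid chloride, which does not touch the carbinol stereocentre.

**Step 3**
Reactants: 6 (S)-1-[4-(benzyloxy)phenyl]but-3-en-1-yl acrylate
Product: 7 (S)-6-[4-(benzyloxy)phenyl]-5,6-dihydro-2H-pyran-2-one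
Conditions: second-generation Grubbs catalyst (H2IMes)(PCy3)Cl2Ru=CHPh (cat.), CH2Cl2 (dilute), 40 °C
Reagents that add atoms: none
Why: Ring-closing metathesis of a homoallylic acrylate to the α,β-unsaturated δ-lactone, driven by loss of ethene and leaving C6 untouched.

**Step 4**
Reactants: 8 (+)-gallocatechin; 9 benzyl bromide
Product: 10 5,7,3',4',5'-penta-O-benzyl-(+)-gallocatechin
Conditions: BnBr, K2CO3, DMF (degassed), Ar, 0 °C → rt
Reagents that add atoms: benzyl bromide (9), BrCc1ccccc1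
Why: Williamson etherification in which carbonate deprotonates only the five phenols, so the C3 alcohol and the (2R,3S) centres should be left as they are.

**Step 5**
Reactants: 10 5,7,3',4',5'-penta-O-benzyl-(+)-gallocatechin; 9 benzyl bromide
Product: 11 3,5,7,3',4',5'-hexa-O-benzyl-(+)-gallocatechin
Conditions: NaH, BnBr, n-Bu4NI (cat.), DMF, 0 °C → rt
Reagents that add atoms: benzyl bromide (9), BrCc1ccccc1
Why: Williamson etherification of the remaining secondary alcohol through its sodium alkoxide, giving a substrate without acidic protons for the later lithiation.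

**Step 6**
Reactants: 11 3,5,7,3',4',5'-hexa-O-benzyl-(+)-gallocatechin
Product: 12 8-bromo-3,5,7,3',4',5'-hexa-O-benzyl-(+)-gallocatechin
Conditions: NBS, CH2Cl2, −78 °C → rt, dark
Reagents that add atoms: N-bromosuccinimide, O=C1CCC(=O)N1Br
Why: Electrophilic aromatic bromination, which on 5,7-dialkoxyflavans is expected at C8 of the phloroglucinol ring (activated by O1, O7 and O5) in preference to C6 and to the less activated ring B.

**Step 7**
Reactants: 12 8-bromo-3,5,7,3',4',5'-hexa-O-benzyl-(+)-gallocatechin; 7 (S)-6-[4-(benzyloxy)phenyl]-5,6-dihydro-2H-pyran-2-one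
Product: 16 (4R,6S)-6-[4-(benzyloxy)phenyl]-4-(hexa-O-benzylgallocatechin-8-yl)tetrahydro-2H-pyran-2-one (4,6-trans), via 8-lithio-hexa-O-benzylgallocatechin 13 (not isolated), via lithium diarylcuprate 14 (not isolated), via silyl ketene acetal 15 (not isolated)
Conditions: 12 (2.4 equiv), t-BuLi (4.8 equiv), THF, −78 °C; CuBr·SMe2 (1.2 equiv), −78 → −40 °C; Me3SiCl, then 7 (1.0 equiv), −78 → −20 °C; 0.5 M HCl, 0 °C
Reagents that add atoms: none
Why: Bromine–lithium exchange and Gilman cuprate 1,4-addition accelerated by Me3SiCl, in which the aryl group should enter C4 by axial attack anti to the pseudo-equatorial C6 aryl of the half-chair lactone and so give the 4,6-trans (4R,6S) lactone; the untransferred aryl returns as 11 for recycling.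

**Step 8**
Reactants: 17 (1-bromovinyl)trimethylsilane; 18 acetaldehyde
Product: 20 3-(trimethylsilyl)but-3-en-2-ol (racemic), via 1-(trimethylsilyl)vinylmagnesium bromide 19 (not isolated)
Conditions: Mg, THF, reflux; CH3CHO, 0 °C; aq. NH4Cl
Reagents that add atoms: acetaldehyde (18), CC=O
Why: Grignard formation from the vinyl bromide and 1,2-addition to an aldehyde; the new carbinol centre is removed in the next step.

**Step 9**
Reactants: 20 3-(trimethylsilyl)but-3-en-2-ol
Product: 21 3-(trimethylsilyl)but-3-en-2-one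
Conditions: CrO3, H2SO4, acetone, 0 °C
Reagents that add atoms: none
Why: Jones oxidation of a secondary allylic alcohol to the enone, a standard preparation of this α-silyl vinyl ketone.

**Step 10**
Reactants: 16 (4R,6S)-6-[4-(benzyloxy)phenyl]-4-(hexa-O-benzylgallocatechin-8-yl)tetrahydro-2H-pyran-2-one; 21 3-(trimethylsilyl)but-3-en-2-one
Product: 25 (2S,4R,4aS)-2-[4-(benzyloxy)phenyl]-4-(hexa-O-benzylgallocatechin-8-yl)-2,3,4,4a,5,6-hexahydro-7H-chromen-7-one, via silyl keto lactone 22 (not isolated), via keto lactone 23 (not isolated), via hydroxy dione 24 (not isolated)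
Conditions: LiN(iPr)2, THF, −78 °C; 21, −78 → −30 °C; NaOMe, MeOH, 0 → 50 °C; AcOH to pH 5; PPTS (cat.), PhMe, 4 Å MS, rt
Reagents that add atoms: 3-(trimethylsilyl)but-3-en-2-one (21), CC(=O)C(=C)[Si](C)(C)C
Why: Proposed new method: the lithium enolate of 16 should add through C4a to the β-carbon of silyl enone 21 (C4a–C5), the α-silyl group stabilising the new enolate and suppressing the polymerisation and 1,2-addition expected with the parent enone; methoxide then removes silicon, the ketone enolates equilibrate, and the methyl-derived C8 enolate attacks the lactone carbonyl C8a (C8–C8a), expelling the C2 alkoxide and ending at the 1,3-dione enolate, which drives the sequence. The closest known reaction types are the Michael addition of lithium enolates to α-silyl vinyl ketones and the Michael–Claisen synthesis of cyclohexane-1,3-diones from ester enolates and enones, which have not been combined on a 4,6-diaryl δ-lactone. The carbocycle that becomes ring A closes by 6-exo-trig attack of the enolate carbon on C8a, and under mild acid the C2 hydroxyl re-forms ring C by 6-exo-trig addition to the same carbonyl and loss of water, so the C2–O bond is never broken. The one new stereocentre, C4a, is set by approach of 21 to the enolate face anti to the neighbouring C4 aryl group, can epimerise, and is erased in step 12. The step needs site selectivity alone: acylation from C8 rather than C6 (which would give a four-membered ring) and reclosure on C8a rather than C7 (which would give a bridged eight-membered ring) are each secured by the preference for six-membered ring formation. The closure is run with pyridinium tosylate because stronger acid could ionise the 4-benzyloxybenzylic C2–O bond.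

**Step 11**
Reactants: 25 (2S,4R,4aS)-2-[4-(benzyloxy)phenyl]-4-(hexa-O-benzylgallocatechin-8-yl)-2,3,4,4a,5,6-hexahydro-7H-chromen-7-one
Product: 26 6-(phenylselanyl) derivative of 25 (epimers at C6)
Conditions: LiN(iPr)2, THF, −78 °C; PhSeCl, −78 °C
Reagents that add atoms: phenylselenenyl chloride, Cl[Se]c1ccccc1
Why: Kinetic deprotonation of a 3-alkoxycyclohexenone at the α′ carbon (C6) and electrophilic selenenylation of the enolate; the C6 configuration is irrelevant.

**Step 12**
Reactants: 26 6-(phenylselanyl) derivative of 25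
Product: 29 (2S,4R)-2-[4-(benzyloxy)phenyl]-4-(hexa-O-benzylgallocatechin-8-yl)chroman-7-ol, via selenoxide 27 (not isolated), via cyclohexadienone 28 (not isolated)
Conditions: 30% H2O2 (excess), pyridine, CH2Cl2, 0 °C → rt
Reagents that add atoms: none
Why: Selenide oxidation and selenoxide syn-elimination across C5–C6 give a cross-conjugated dienone whose C4a hydrogen shifts to oxygen, so that aromatisation to the C7 phenol removes the C4a centre and leaves C2 and C4 untouched.

**Step 13**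
Reactants: 29 (2S,4R)-2-[4-(benzyloxy)phenyl]-4-(hexa-O-benzylgallocatechin-8-yl)chroman-7-ol
Product: 30 CNP0220331.3, (2S,4R)-4',7-dihydroxyflavan-(4→8)-(+)-gallocatechin
Conditions: H2 (1 atm), Pd(OH)2 on carbon, THF/MeOH, rt; filtration under Ar
Reagents that add atoms: none
Why: Catalytic hydrogenolysis of six aryl benzyl ethers and one alkyl benzyl ether under conditions that should leave the cyclic benzylic C2–O1 ethers of both flavan units intact.

**Compound list**

1 | 4-benzyloxybenzaldehyde | O=Cc1ccc(OCc2ccccc2)cc1 | starting material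
2 | (−)-B-allyldiisopinocampheylborane, (−)-Ipc2B(allyl), from (+)-α-pinene | C=CCB([C@@H]1C[C@@H]2C[C@H]([C@H]1C)C2(C)C)[C@@H]1C[C@@H]2C[C@H]([C@H]1C)C2(C)C | starting material
3 | diisopinocampheylborinic ester of 4 | c1ccccc1COc1ccc([C@@H](OB([C@@H]2C[C@@H]3C[C@H]([C@H]2C)C3(C)C)[C@@H]2C[C@@H]3C[C@H]([C@H]2C)C3(C)C)CC=C)cc1 | intermediate (not isolated)
4 | (S)-1-[4-(benzyloxy)phenyl]but-3-en-1-ol | c1ccccc1COc1ccc([C@@H](O)CC=C)cc1 | intermediate
5 | acryloyl chloride | C=CC(Cl)=O | starting material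
6 | (S)-1-[4-(benzyloxy)phenyl]but-3-en-1-yl acrylate | c1ccccc1COc1ccc([C@@H](OC(=O)C=C)CC=C)cc1 | intermediate
7 | (S)-6-[4-(benzyloxy)phenyl]-5,6-dihydro-2H-pyran-2-one | c1ccccc1COc1ccc([C@@H]2CC=CC(=O)O2)cc1 | intermediate
8 | (+)-gallocatechin, (2R,3S) | Oc1cc(O)c2c(c1)O[C@H](c1cc(O)c(O)c(O)c1)[C@@H](O)C2 | starting material
9 | benzyl bromide | BrCc1ccccc1 | starting material
10 | 5,7,3',4',5'-penta-O-benzyl-(+)-gallocatechin (free 3-OH) | c1ccccc1COc1cc(OCc2ccccc2)c2c(c1)O[C@H](c1cc(OCc3ccccc3)c(OCc3ccccc3)c(OCc3ccccc3)c1)[C@@H](O)C2 | intermediate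
11 | 3,5,7,3',4',5'-hexa-O-benzyl-(+)-gallocatechin | c1ccccc1COc1cc(OCc2ccccc2)c2c(c1)O[C@H](c1cc(OCc3ccccc3)c(OCc3ccccc3)c(OCc3ccccc3)c1)[C@@H](OCc1ccccc1)C2 | intermediate
12 | 8-bromo-3,5,7,3',4',5'-hexa-O-benzyl-(+)-gallocatechin | Brc1c(OCc2ccccc2)cc(OCc2ccccc2)c2c1O[C@H](c1cc(OCc3ccccc3)c(OCc3ccccc3)c(OCc3ccccc3)c1)[C@@H](OCc1ccccc1)C2 | intermediate
13 | 8-lithio-hexa-O-benzylgallocatechin | [Li]c1c(OCc2ccccc2)cc(OCc2ccccc2)c2c1O[C@H](c1cc(OCc3ccccc3)c(OCc3ccccc3)c(OCc3ccccc3)c1)[C@@H](OCc1ccccc1)C2 | intermediate (not isolated)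
14 | lithium bis(hexa-O-benzylgallocatechin-8-yl)cuprate, LiCuAr2 | [Li+].[Cu-](c1c(OCc2ccccc2)cc(OCc2ccccc2)c2c1O[C@H](c1cc(OCc3ccccc3)c(OCc3ccccc3)c(OCc3ccccc3)c1)[C@@H](OCc1ccccc1)C2)c1c(OCc2ccccc2)cc(OCc2ccccc2)c2c1O[C@H](c1cc(OCc3ccccc3)c(OCc3ccccc3)c(OCc3ccccc3)c1)[C@@H](OCc1ccccc1)C2 | intermediate (not isolated)
15 | trimethylsilyl ketene acetal of 16 | c5ccccc5COc1ccc([C@@H]2C[C@@H](c3c(OCc5ccccc5)cc(OCc5ccccc5)c4c3O[C@H](c3cc(OCc5ccccc5)c(OCc5ccccc5)c(OCc5ccccc5)c3)[C@@H](OCc5ccccc5)C4)C=C(O[Si](C)(C)C)O2)cc1 | intermediate (not isolated)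
16 | (4R,6S)-6-[4-(benzyloxy)phenyl]-4-(hexa-O-benzylgallocatechin-8-yl)tetrahydro-2H-pyran-2-one, 4,6-trans | c5ccccc5COc1ccc([C@@H]2C[C@@H](c3c(OCc5ccccc5)cc(OCc5ccccc5)c4c3O[C@H](c3cc(OCc5ccccc5)c(OCc5ccccc5)c(OCc5ccccc5)c3)[C@@H](OCc5ccccc5)C4)CC(=O)O2)cc1 | intermediate (key-step precursor)
17 | (1-bromovinyl)trimethylsilane | C=C(Br)[Si](C)(C)C | starting material
18 | acetaldehyde | CC=O | starting material
19 | 1-(trimethylsilyl)vinylmagnesium bromide | C=C([Mg]Br)[Si](C)(C)C | intermediate (not isolated)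
20 | 3-(trimethylsilyl)but-3-en-2-ol, racemic | CC(O)C(=C)[Si](C)(C)C | intermediate
21 | 3-(trimethylsilyl)but-3-en-2-one | CC(=O)C(=C)[Si](C)(C)C | intermediate
22 | (3S,4R,6S)-3-[3-oxo-2-(trimethylsilyl)butyl] derivative of 16, epimers at the silyl carbon | c5ccccc5COc1ccc([C@@H]2C[C@@H](c3c(OCc5ccccc5)cc(OCc5ccccc5)c4c3O[C@H](c3cc(OCc5ccccc5)c(OCc5ccccc5)c(OCc5ccccc5)c3)[C@@H](OCc5ccccc5)C4)[C@H](CC(C(C)=O)[Si](C)(C)C)C(=O)O2)cc1 | intermediate (not isolated)
23 | (3S,4R,6S)-3-(3-oxobutyl) derivative of 16 | c5ccccc5COc1ccc([C@@H]2C[C@@H](c3c(OCc5ccccc5)cc(OCc5ccccc5)c4c3O[C@H](c3cc(OCc5ccccc5)c(OCc5ccccc5)c(OCc5ccccc5)c3)[C@@H](OCc5ccccc5)C4)[C@H](CCC(C)=O)C(=O)O2)cc1 | intermediate (not isolated)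
24 | 4-[3-(4-benzyloxyphenyl)-3-hydroxy-1-(hexa-O-benzylgallocatechin-8-yl)propyl]cyclohexane-1,3-dione | c5ccccc5COc1ccc([C@@H](O)C[C@@H](c3c(OCc5ccccc5)cc(OCc5ccccc5)c4c3O[C@H](c3cc(OCc5ccccc5)c(OCc5ccccc5)c(OCc5ccccc5)c3)[C@@H](OCc5ccccc5)C4)[C@@H]3CCC(=O)CC3=O)cc1 | intermediate (not isolated)
25 | (2S,4R,4aS)-2-[4-(benzyloxy)phenyl]-4-(hexa-O-benzylgallocatechin-8-yl)-2,3,4,4a,5,6-hexahydro-7H-chromen-7-one | c5ccccc5COc1ccc([C@@H]2C[C@@H](c3c(OCc5ccccc5)cc(OCc5ccccc5)c4c3O[C@H](c3cc(OCc5ccccc5)c(OCc5ccccc5)c(OCc5ccccc5)c3)[C@@H](OCc5ccccc5)C4)[C@@H]3CCC(=O)C=C3O2)cc1 | intermediate (key-step product)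
26 | 6-(phenylselanyl) derivative of 25, epimers at C6 | c5ccccc5COc1ccc([C@@H]2C[C@@H](c3c(OCc5ccccc5)cc(OCc5ccccc5)c4c3O[C@H](c3cc(OCc5ccccc5)c(OCc5ccccc5)c(OCc5ccccc5)c3)[C@@H](OCc5ccccc5)C4)[C@@H]3CC([Se]c6ccccc6)C(=O)C=C3O2)cc1 | intermediate
27 | selenoxide of 26 | c5ccccc5COc1ccc([C@@H]2C[C@@H](c3c(OCc5ccccc5)cc(OCc5ccccc5)c4c3O[C@H](c3cc(OCc5ccccc5)c(OCc5ccccc5)c(OCc5ccccc5)c3)[C@@H](OCc5ccccc5)C4)[C@@H]3CC([Se](=O)c6ccccc6)C(=O)C=C3O2)cc1 | intermediate (not isolated)
28 | 2,3,4,4a-tetrahydro-7H-chromen-7-one (cross-conjugated dienone) | c5ccccc5COc1ccc([C@@H]2C[C@@H](c3c(OCc5ccccc5)cc(OCc5ccccc5)c4c3O[C@H](c3cc(OCc5ccccc5)c(OCc5ccccc5)c(OCc5ccccc5)c3)[C@@H](OCc5ccccc5)C4)[C@@H]3C=CC(=O)C=C3O2)cc1 | intermediate (not isolated)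
29 | (2S,4R)-2-[4-(benzyloxy)phenyl]-4-(hexa-O-benzylgallocatechin-8-yl)chroman-7-ol | c5ccccc5COc1ccc([C@@H]2C[C@@H](c3c(OCc5ccccc5)cc(OCc5ccccc5)c4c3O[C@H](c3cc(OCc5ccccc5)c(OCc5ccccc5)c(OCc5ccccc5)c3)[C@@H](OCc5ccccc5)C4)c3ccc(O)cc3O2)cc1 | intermediate
30 | CNP0220331.3, (2S,4R)-4',7-dihydroxyflavan-(4→8)-(+)-gallocatechin | Oc1ccc([C@@H]2C[C@@H](c3c(O)cc(O)c4c3O[C@H](c3cc(O)c(O)c(O)c3)[C@@H](O)C4)c3ccc(O)cc3O2)cc1 | target

**Totals**

Total step count: 13. Longest linear sequence: 8 steps (steps 1, 2, 3, 7, 10, 11, 12, 13, or equally steps 4, 5, 6, 7, 10, 11, 12, 13).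

**Steps most likely to fail**

1. Step 10 (proposed new method). The hindered lactone enolate may add 1,2 to the enone or exchange a proton with it instead of adding 1,4, so that the C4a–C5 bond is not formed cleanly before the Claisen stage. The fallback sets out from 16 and forms the two bonds in separate, known operations. Alkylation of the lithium enolate of 16 (LiN(iPr)2, THF/DMPU, −78 °C) with 2-(2-iodoethyl)-2-methyl-1,3-dioxolane should give, trans to the C4 aryl, the 3-[2-(2-methyl-1,3-dioxolan-2-yl)ethyl] lactone F1. Ketal hydrolysis of F1 (PPTS, wet acetone) gives keto lactone 23, now isolated. Base-mediated cyclisation of this δ-keto ester (KOtBu, THF, 0 °C → rt) gives hydroxy dione 24, and PPTS in toluene closes it to 25, where the route is rejoined.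

2. Step 7. Transfer of the di-ortho-alkoxy aryl group from copper may be slow, leaving time for γ-deprotonation of 7 at C5 and ring-opening to the dienoic acid, or for erosion of facial selectivity. The fallback sets out from 12 and replaces the stoichiometric cuprate by catalysis under nearly neutral conditions. Bromine–lithium exchange (t-BuLi, THF, −78 °C) and trapping with 2-isopropoxy-4,4,5,5-tetramethyl-1,3,2-dioxaborolane gives hexa-O-benzylgallocatechin-8-ylboronic acid pinacol ester F2. Hayashi–Miyaura conjugate addition of F2 to 7 ([Rh(OH)(cod)]2 cat., aq. KOH, dioxane, 60 °C), again anti to the C6 aryl, returns to the route at 16.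

3. Step 12. Electrophilic selenium species and peroxide formed during the elimination may attack the newly formed electron-rich phenol (ring selenenylation, over-oxidation). The fallback sets out from 25 and avoids selenium and peroxide. Kinetic enolisation and silylation (LiN(iPr)2, Me3SiCl, THF, −78 °C) gives the 7-(trimethylsilyloxy) cross-conjugated dienol ether F3. Saegusa–Ito oxidation of F3 with Pd(OAc)2 in MeCN at rt gives dienone 28, which tautomerises to 29, where the route is rejoined.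

**Further compounds**

F1 | step 10 | (3S,4R,6S)-3-[2-(2-methyl-1,3-dioxolan-2-yl)ethyl] derivative of 16 | c5ccccc5COc1ccc([C@@H]2C[C@@H](c3c(OCc5ccccc5)cc(OCc5ccccc5)c4c3O[C@H](c3cc(OCc5ccccc5)c(OCc5ccccc5)c(OCc5ccccc5)c3)[C@@H](OCc5ccccc5)C4)[C@H](CCC3(C)OCCO3)C(=O)O2)cc1
F2 | step 7 | hexa-O-benzylgallocatechin-8-ylboronic acid pinacol ester | CC1(C)OB(OC1(C)C)c1c(OCc2ccccc2)cc(OCc2ccccc2)c2c1O[C@H](c1cc(OCc3ccccc3)c(OCc3ccccc3)c(OCc3ccccc3)c1)[C@@H](OCc1ccccc1)C2
F3 | step 12 | 7-(trimethylsilyloxy)-2,3,4,4a-tetrahydro-5H-chromene dienol ether of 25 | c5ccccc5COc1ccc([C@@H]2C[C@@H](c3c(OCc5ccccc5)cc(OCc5ccccc5)c4c3O[C@H](c3cc(OCc5ccccc5)c(OCc5ccccc5)c(OCc5ccccc5)c3)[C@@H](OCc5ccccc5)C4)[C@@H]3CC=C(O[Si](C)(C)C)C=C3O2)cc1
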